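**Retrosynthetic overview**
1. Target 26 ⇒ directed crossed aldol condensation (enol ether + acetal) of two C5-epimeric 15-oxolabd-8(17)-en-19-oic acid equivalents: trans-fused donor 23 and cis-fused acceptor 21.
2. 19 (→ 23) and 21 ⇒ one common 4,8(17)-dienoic acid 18: reductive methylation gives the trans half; deconjugative methylation plus carboxylate-directed hydrogenation gives the cis half.
3. 18 ⇒ ketone 16 ⇒ ring expansion of hydrindenone 6: the side-chain carbon C9 is inserted between C8(=O) and quaternary C10 by a selenium-mediated 1,2-shift, which makes ring B and attaches side chain 13.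
4. 6 ⇒ Cu–H reductive aldol desymmetrisation of dione enoate 4 (ring A, sets C10); 13 ⇒ asymmetric conjugate addition to methyl crotonate (sets C13).
5. Ring order: cyclopentane (bought) → ring A (step 2) → ring B by expansion of the cyclopentanone (step 8); C5 of each half is set last.

Assumption: the SMILES is taken literally, so the aldehyde-bearing half is the normal trans-fused labdane (5R, 5α-H) and the other half is its C5 epimer (5S, 5β-H, cis-fused); labdane numbering is used for the bicyclic compounds.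

**Step 1**
Reactants: 1 2-methylcyclopentane-1,3-dione; 2 acrolein
Product: 4 methyl (2E)-5-(1-methyl-2,5-dioxocyclopentyl)pent-2-enoate, via keto aldehyde 3 (not isolated)
Conditions: H2O, rt, 16 h; then Ph3P=CHCO2Me, rt
Reagents that add atoms: methyl (triphenyl-λ5-phosphanylidene)acetate, COC(=O)C=P(c1ccccc1)(c1ccccc1)c1ccccc1
Why: Michael addition of the dione enol to acrolein in water followed by an aqueous Wittig olefination with the stabilised ylide gives the (E)-enoate in one pot, and no stereocentre is formed yet.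

**Step 2**
Reactants: 4 methyl (2E)-5-(1-methyl-2,5-dioxocyclopentyl)pent-2-enoate
Product: 5 methyl (3aS,4S,7aS)-3a-hydroxy-7a-methyl-1-oxooctahydro-1H-indene-4-carboxylate
Conditions: Cu(OAc)2·H2O (5 mol%), Taniaphos-type ferrocenyl diphosphine (6 mol%, enantiomer giving 7aS), (MeO)2MeSiH (2 equiv), toluene, −20 °C → rt; then aq. NH4F
Reagents that add atoms: none
Why: Copper hydride catalysed asymmetric reductive aldol cyclisation, in which conjugate Cu–H addition gives a chiral copper enolate that closes through a chair Zimmerman–Traxler transition state onto one of the two enantiotopic ketones, so the ligand fixes the quaternary carbon (7aS, the future C10) and gives the all-cis ketol whose 3a and 4 centres are erased in step 3.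

**Step 3**
Reactants: 5 methyl (3aS,4S,7aS)-3a-hydroxy-7a-methyl-1-oxooctahydro-1H-indene-4-carboxylate
Product: 6 methyl (7aS)-7a-methyl-1-oxo-2,3,5,6,7,7a-hexahydro-1H-indene-4-carboxylate
Conditions: SOCl2, pyridine, CH2Cl2, 0 °C; then DBU (cat.), toluene, 60 °C
Reagents that add atoms: none
Why: Dehydration of the tertiary β-hydroxy ester via its chlorosulfite (E2/E1cB) and DBU equilibration give the conjugated tetrasubstituted enoate, the only conjugated isomer possible because C7a is quaternary and untouched.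

**Step 4**
Reactants: 7 methyl (2E)-but-2-enoate; 8 2-(2-bromoethyl)-1,3-dioxolane
Product: 10 methyl (3S)-5-(1,3-dioxolan-2-yl)-3-methylpentanoate, via Grignard reagent 9 (not isolated)
Conditions: 8, Mg, THF, 35 °C; then 7, CuBr·SMe2 (2 mol%), Josiphos ligand (2.4 mol%, enantiomer giving 3S), t-BuOMe, −75 °C; aq. NH4Cl
Reagents that add atoms: none
Why: Copper/ferrocenyl-diphosphine catalysed enantioselective conjugate addition of a Grignard reagent to a crotonate, in which the chiral Cu(I) π-complex differentiates the enoate faces and sets the methyl-bearing centre (3S, the future C13).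

**Step 5**
Reactants: 10 methyl (3S)-5-(1,3-dioxolan-2-yl)-3-methylpentanoate
Product: 11 methyl (3S)-3-methyl-6,6-bis(phenylselanyl)hexanoate
Conditions: PhSeH (2.2 equiv), BF3·OEt2 (0.2 equiv), CH2Cl2, −20 °C → rt
Reagents that add atoms: benzeneselenol, [SeH]c1ccccc1
Why: Lewis-acid transacetalisation, in which the oxocarbenium ion from the dioxolane is trapped twice by the soft selenol to give the Se,Se-acetal while the ester and the stereocentre are inert.

**Step 6**
Reactants: 11 methyl (3S)-3-methyl-6,6-bis(phenylselanyl)hexanoate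
Product: 13 (4S)-6,6-dimethoxy-4-methyl-1,1-bis(phenylselanyl)hexane, via selenoacetal aldehyde 12 (not isolated)
Conditions: DIBAL-H (1.1 equiv), CH2Cl2, −78 °C; then HCl in MeOH (1.5 equiv), HC(OMe)3, −78 °C → rt
Reagents that add atoms: methanol, CO
Why: DIBAL-H at −78 °C stops at the tetrahedral aluminium hemiacetal, which acidic methanol/orthoformate converts through the aldehyde into the dimethyl acetal (one-pot reduction–acetalisation), and the Se,Se-acetal survives both reagents.

**Step 7**
Reactants: 13 (4S)-6,6-dimethoxy-4-methyl-1,1-bis(phenylselanyl)hexane; 6 methyl (7aS)-7a-methyl-1-oxo-2,3,5,6,7,7a-hexahydro-1H-indene-4-carboxylate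
Product: 15 methyl (7aS)-1-[(4S)-6,6-dimethoxy-4-methyl-1-(phenylselanyl)hexyl]-1-hydroxy-7a-methyl-2,3,5,6,7,7a-hexahydro-1H-indene-4-carboxylate (epimers at the two new centres), via selanyl alkyllithium 14 (not isolated)
Conditions: 13 (1.3 equiv), n-BuLi (1.3 equiv), THF, −78 °C, 20 min; then 6, −78 °C; aq. NH4Cl
Reagents that add atoms: none
Why: Selenium–lithium exchange gives a weakly basic, strongly nucleophilic α-selanyl alkyllithium that adds 1,2 to the cyclopentanone much faster than to the hindered conjugated ester, and the two new centres need no control because C8 becomes a ketone and C9 is equilibrated in step 8.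

**Step 8**
Reactants: 15 β-hydroxy selenide
Product: 16 methyl (9R,10R,13S)-15,15-dimethoxy-8-oxo-17,18-dinorlabd-4-en-19-oate
Conditions: TlOEt (5 equiv), CHCl3, 20 °C; then NaOMe (0.2 equiv), MeOH, rt
Reagents that add atoms: none
Why: Krief-type ring expansion of a β-hydroxy selenide, in which dichlorocarbene turns PhSe into a selenonium leaving group and the more substituted, allylic quaternary carbon C10 migrates from the carbinol carbon to C9 with retention (semipinacol 1,2-shift), converting the cyclopentanol into the six-membered ring B ketone, after which methoxide equilibrates C9 to the equatorial side chain cis to the C10 methyl.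

**Step 9**
Reactants: 16 methyl (9R,10R,13S)-15,15-dimethoxy-8-oxo-17,18-dinorlabd-4-en-19-oate
Product: 17 methyl (9S,10R,13S)-15,15-dimethoxy-18-norlabda-4,8(17)-dien-19-oate
Conditions: Ph3PCH3Br, KOt-Bu, toluene, 0 → 80 °C
Reagents that add atoms: methylenetriphenylphosphorane, C=P(c1ccccc1)(c1ccccc1)c1ccccc1
Why: Wittig methylenation as practised on 8-oxo-17-norlabdanes installs the exocyclic methylene, and the mildly basic ylide leaves C9 at its thermodynamic configuration until the carbonyl is gone and C9 is locked.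

**Step 10**
Reactants: 17 methyl (9S,10R,13S)-15,15-dimethoxy-18-norlabda-4,8(17)-dien-19-oate
Product: 18 (9S,10R,13S)-15,15-dimethoxy-18-norlabda-4,8(17)-dien-19-oic acid
Conditions: KOH, MeOH–H2O (4:1), 70 °C; then AcOH to pH 5, 0 °C
Reagents that add atoms: potassium hydroxide, [K+].[OH-]
Why: Saponification of the conjugated methyl ester under basic conditions leaves the dimethyl acetal and both olefins untouched, and one crystallisation of 18 removes the minor diastereomer that stems from the imperfect ee of 6 and 13.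

**Step 11**
Reactants: 18 (9S,10R,13S)-15,15-dimethoxy-18-norlabda-4,8(17)-dien-19-oic acid
Product: 19 (4S,5R,9S,10R,13S)-15,15-dimethoxylabd-8(17)-en-19-oic acid
Conditions: Li (6 equiv), NH3(l)–THF, t-BuOH (1 equiv), −78 → −33 °C; isoprene; MeI (6 equiv), −78 °C → rt; NH4Cl, then AcOH to pH 5
Reagents that add atoms: iodomethane, CI
Why: Birch-type reductive alkylation of the α,β-unsaturated carboxylate, in which axial protonation of C5 gives the trans ring fusion (5α-H) and the resulting enediolate is methylated on the α-face, anti to the axial C10 methyl, which leaves the carboxyl axial (4S) as in the podocarpic acid series.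

**Step 12**
Reactants: 18 (9S,10R,13S)-15,15-dimethoxy-18-norlabda-4,8(17)-dien-19-oic acid
Product: 20 (4S,9S,10R,13S)-15,15-dimethoxylabda-5,8(17)-dien-19-oic acid
Conditions: LDA (2.4 equiv), THF–DMPU, −78 → 0 °C; MeI (1.5 equiv), −78 °C; AcOH to pH 5
Reagents that add atoms: iodomethane, CI
Why: Deconjugative α-alkylation of the dienediolate formed by γ-deprotonation at C6, in which kinetic methylation at C4 occurs anti to the axial C10 methyl, setting C4 (4S, carboxyl β) and moving the olefin to C5=C6.

**Step 13**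
Reactants: 20 (4S,9S,10R,13S)-15,15-dimethoxylabda-5,8(17)-dien-19-oic acid
Product: 21 (4S,5S,9S,10R,13S)-15,15-dimethoxylabd-8(17)-en-19-oic acid (5β-H, cis-fused)
Conditions: Ru(OAc)2[(S)-BINAP] (5 mol%, both antipodes screened), H2 (100 atm), MeOH, 50 °C
Reagents that add atoms: none
Why: Proposed new method: carboxylate-directed, chemoselective Ru(II) hydrogenation of a hindered ring-fusion β,γ-olefin, in which the substrate carboxylate replaces acetate on Ru(II) and holds the metal on the face of the 4β-carboxyl so that Ru–H insertion and cleavage of the five-membered ruthenacycle put both hydrogens cis to the carboxyl (5β-H, against the steric α-preference) while the 8(17)-methylene, which has no binding group, is spared because Ru(II) dicarboxylates do not reduce unfunctionalised olefins; the closest known reaction is the Noyori Ru(OAc)2(BINAP) hydrogenation of β,γ-unsaturated acids and of geraniol with the remote olefin left intact, not yet shown for an olefin flanked by two quaternary carbons or for control of a ring fusion.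

**Step 14**
Reactants: 19 (4S,5R,9S,10R,13S)-15,15-dimethoxylabd-8(17)-en-19-oic acid
Product: 23 trimethylsilyl (4S,5R,9S,10R,13S)-15-methoxylabda-8(17),14-dien-19-oate (14E/Z mixture, used crude), via silyl ester 22 (not isolated)
Conditions: TMSOTf (2.3 equiv), i-Pr2NEt (2.8 equiv), CH2Cl2, −20 → 20 °C; pentane, filtration, evaporation
Reagents that add atoms: trimethylsilyl trifluoromethanesulfonate, C[Si](C)(C)OS(=O)(=O)C(F)(F)F
Why: Gassman-type conversion of a dimethyl acetal into a methyl enol ether, in which TMSOTf ionises the acetal and Hünig's base removes the α-proton while the acid is masked as its silyl ester, and no stereocentre is touched.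

**Step 15**
Reactants: 23 trimethylsilyl (4S,5R,9S,10R,13S)-15-methoxylabda-8(17),14-dien-19-oate; 21 (4S,5S,9S,10R,13S)-15,15-dimethoxylabd-8(17)-en-19-oic acid
Product: 26 CNP0229303.1 (target), via silyl ester 24 (not isolated), via methoxy acetal 25 (not isolated)
Conditions: 21, BSA (1.2 equiv), CH2Cl2, rt; add 23, 2,6-di-tert-butylpyridine (0.2 equiv), TMSOTf (0.1 equiv), −78 → −40 °C; then 1 M HCl–THF, 0 → 40 °C
Reagents that add atoms: water, O
Why: Lewis-acid addition of an enol ether to an acetal-derived oxocarbenium ion (Mukaiyama-type, Müller-Cunradi–Pieroh condensation) is fully directed because only 24 can be the electrophile and only 23 the nucleophile, so no homodimers form, and aqueous acid then unmasks the aldehyde, cleaves the silyl esters and eliminates methanol to the thermodynamic (E)-enal without touching any stereocentre.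

**Compound list**
1 | 2-methylcyclopentane-1,3-dione | CC1C(=O)CCC1=O | starting material
2 | acrolein (prop-2-enal) | C=CC=O | starting material
3 | 3-(1-methyl-2,5-dioxocyclopentyl)propanal | CC1(CCC=O)C(=O)CCC1=O | intermediate (not isolated)
4 | methyl (2E)-5-(1-methyl-2,5-dioxocyclopentyl)pent-2-enoate | COC(=O)/C=C/CCC1(C)C(=O)CCC1=O | intermediate
5 | methyl (3aS,4S,7aS)-3a-hydroxy-7a-methyl-1-oxooctahydro-1H-indene-4-carboxylate (OH, CO2Me and 7a-Me all cis) | O=C1CC[C@]2(O)[C@@H](C(=O)OC)CCC[C@]12C | intermediate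
6 | methyl (7aS)-7a-methyl-1-oxo-2,3,5,6,7,7a-hexahydro-1H-indene-4-carboxylate | O=C1CCC2=C(C(=O)OC)CCC[C@]12C | intermediate
7 | methyl (2E)-but-2-enoate (methyl crotonate) | C/C=C/C(=O)OC | starting material
8 | 2-(2-bromoethyl)-1,3-dioxolane | BrCCC1OCCO1 | starting material
9 | [2-(1,3-dioxolan-2-yl)ethyl]magnesium bromide | Br[Mg]CCC1OCCO1 | intermediate (not isolated)
10 | methyl (3S)-5-(1,3-dioxolan-2-yl)-3-methylpentanoate | COC(=O)C[C@@H](C)CCC1OCCO1 | intermediate
11 | methyl (3S)-3-methyl-6,6-bis(phenylselanyl)hexanoate | COC(=O)C[C@@H](C)CCC([Se]c1ccccc1)[Se]c1ccccc1 | intermediate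
12 | (3S)-3-methyl-6,6-bis(phenylselanyl)hexanal | O=CC[C@@H](C)CCC([Se]c1ccccc1)[Se]c1ccccc1 | intermediate (not isolated)
13 | (4S)-6,6-dimethoxy-4-methyl-1,1-bis(phenylselanyl)hexane | COC(OC)C[C@@H](C)CCC([Se]c1ccccc1)[Se]c1ccccc1 | intermediate
14 | [(4S)-6,6-dimethoxy-4-methyl-1-(phenylselanyl)hexyl]lithium | [Li]C(CC[C@H](C)CC(OC)OC)[Se]c1ccccc1 | intermediate (not isolated)
15 | methyl (7aS)-1-[(4S)-6,6-dimethoxy-4-methyl-1-(phenylselanyl)hexyl]-1-hydroxy-7a-methyl-2,3,5,6,7,7a-hexahydro-1H-indene-4-carboxylate (epimers at carbinol and Se-bearing carbons) | OC1(C(CC[C@H](C)CC(OC)OC)[Se]c3ccccc3)CCC2=C(C(=O)OC)CCC[C@]12C | intermediate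
16 | methyl (9R,10R,13S)-15,15-dimethoxy-8-oxo-17,18-dinorlabd-4-en-19-oate (9α-H, 10β-Me) | O=C1CCC2=C(C(=O)OC)CCC[C@]2(C)[C@H]1CC[C@H](C)CC(OC)OC | intermediate
17 | methyl (9S,10R,13S)-15,15-dimethoxy-18-norlabda-4,8(17)-dien-19-oate | C=C1CCC2=C(C(=O)OC)CCC[C@]2(C)[C@H]1CC[C@H](C)CC(OC)OC | intermediate
18 | (9S,10R,13S)-15,15-dimethoxy-18-norlabda-4,8(17)-dien-19-oic acid | C=C1CCC2=C(C(=O)O)CCC[C@]2(C)[C@H]1CC[C@H](C)CC(OC)OC | intermediate
19 | (4S,5R,9S,10R,13S)-15,15-dimethoxylabd-8(17)-en-19-oic acid (trans-fused, 5α-H) | C=C1CC[C@@H]2[C@](C)(CCC[C@]2(C)C(=O)O)[C@H]1CC[C@H](C)CC(OC)OC | intermediate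
20 | (4S,9S,10R,13S)-15,15-dimethoxylabda-5,8(17)-dien-19-oic acid | C=C1CC=C2[C@](C)(CCC[C@]2(C)C(=O)O)[C@H]1CC[C@H](C)CC(OC)OC | intermediate
21 | (4S,5S,9S,10R,13S)-15,15-dimethoxylabd-8(17)-en-19-oic acid (cis-fused, 5β-H) | COC(OC)C[C@@H](C)CC[C@H]1C(=C)CC[C@H]2[C@]1(C)CCC[C@]2(C)C(=O)O | intermediate
22 | trimethylsilyl (4S,5R,9S,10R,13S)-15,15-dimethoxylabd-8(17)-en-19-oate | C=C1CC[C@@H]2[C@](C)(CCC[C@]2(C)C(=O)O[Si](C)(C)C)[C@H]1CC[C@H](C)CC(OC)OC | intermediate (not isolated)
23 | trimethylsilyl (4S,5R,9S,10R,13S)-15-methoxylabda-8(17),14-dien-19-oate (14E/Z mixture) | C=C1CC[C@@H]2[C@](C)(CCC[C@]2(C)C(=O)O[Si](C)(C)C)[C@H]1CC[C@H](C)C=COC | intermediate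
24 | trimethylsilyl (4S,5S,9S,10R,13S)-15,15-dimethoxylabd-8(17)-en-19-oate | COC(OC)C[C@@H](C)CC[C@H]1C(=C)CC[C@H]2[C@]1(C)CCC[C@]2(C)C(=O)O[Si](C)(C)C | intermediate (not isolated)
25 | bis(trimethylsilyl) ester of the β-methoxy dimethyl acetal adduct (C14–C15' bond formed, epimers at C14 and C15') | C=C1CC[C@@H]2[C@](C)(CCC[C@]2(C)C(=O)O[Si](C)(C)C)[C@H]1CC[C@H](C)C(C(OC)OC)C(OC)C[C@@H](C)CC[C@H]1C(=C)CC[C@H]2[C@]1(C)CCC[C@]2(C)C(=O)O[Si](C)(C)C | intermediate (not isolated)
26 | CNP0229303.1: (E)-enal joining C14 of the trans-fused (5R) half to C15' of the cis-fused (5S) half, both halves 4S,9S,10R,13S | C=C1CC[C@@H]2[C@](C)(CCC[C@]2(C)C(=O)O)[C@H]1CC[C@H](C)/C(C=O)=C\C[C@@H](C)CC[C@H]1C(=C)CC[C@H]2[C@]1(C)CCC[C@]2(C)C(=O)O | target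

**Totals**
Total step count: 15. Longest linear sequence: 10 steps (for example 4, 5, 6, 7, 8, 9, 10, 12, 13, 15).

**Three steps most likely to fail**

Step 13 (the proposed new hydrogenation): the olefin is very hindered and the catalyst may not turn over, or may not discriminate the faces. The fallback uses known chemistry, sets out from ketone 16 and returns at 21. NaBH4 reduces the C8 ketone from the open α-face to the axial methyl (8S,9R,10R,13S)-8-hydroxy-15,15-dimethoxy-17,18-dinorlabd-4-en-19-oate F1. KOH gives the hydroxy acid F2. LDA (3.3 equiv) and MeI (1.05 equiv), as in step 12, give the 4-methyl 5-ene hydroxy acid F3. Crabtree's catalyst [Ir(cod)(PCy3)(py)]PF6 under H2 in CH2Cl2, directed by the axial 8β-hydroxyl on the same face as the carboxyl, gives the cis-fused 5β-H hydroxy acid F4. Dess–Martin periodinane gives the cis-fused keto acid F5, and salt-free Ph3P=CH2 at low temperature gives 21. No second olefin is present during the hydrogenation, so chemoselectivity is not needed.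

Step 8 (ring expansion): the secondary selenonium may close to an epoxide instead of triggering migration, or the ring CH2 may compete with C10. The fallback sets out from 15 and returns at 16. H2O2/pyridine oxidises the selenide and the selenoxide eliminates to the (E)-allylic alcohol methyl (7aS)-1-[(1E,4S)-6,6-dimethoxy-4-methylhex-1-enyl]-1-hydroxy-7a-methyl-2,3,5,6,7,7a-hexahydro-1H-indene-4-carboxylate F6. NBS with propylene oxide in CH2Cl2–i-PrOH then drives a bromonium-induced semipinacol ring expansion (electrophilic activation of the olefin instead of a leaving group on C9) to the bromo ketone methyl (10R)-11-bromo-15,15-dimethoxy-8-oxo-17,18-dinorlabd-4-en-19-oate F7. Bu3SnH/AIBN removes the bromine and the same NaOMe equilibration gives 16.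

Step 15 (crossed condensation): telomerisation of the product acetal or acid-induced migration of the exocyclic olefins could lower the yield. The fallback replaces the aldol logic by a Wittig olefination, sets out from 23 and 21 and returns at 26. NBS in wet THF at −78 °C converts enol ether 23 into the α-bromo aldehyde (4S,5R,9S,10R,13S)-14-bromo-15-oxolabd-8(17)-en-19-oic acid F8. PPh3 and then aqueous NaOH give the stabilised formyl ylide (4S,5R,9S,10R,13S)-15-oxo-14-(triphenyl-λ5-phosphanylidene)labd-8(17)-en-19-oic acid F9. Aqueous oxalic acid hydrolyses acetal 21 to the aldehyde (4S,5S,9S,10R,13S)-15-oxolabd-8(17)-en-19-oic acid F10. F9 and F10 (as carboxylate salts, toluene, 90 °C, then mild acid) give the (E)-enal 26 directly.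

**Further compounds**
F1 | step 13 | methyl (8S,9R,10R,13S)-8-hydroxy-15,15-dimethoxy-17,18-dinorlabd-4-en-19-oate (8β-OH) | O[C@H]1CCC2=C(C(=O)OC)CCC[C@]2(C)[C@H]1CC[C@H](C)CC(OC)OC
F2 | step 13 | (8S,9R,10R,13S)-8-hydroxy-15,15-dimethoxy-17,18-dinorlabd-4-en-19-oic acid | O[C@H]1CCC2=C(C(=O)O)CCC[C@]2(C)[C@H]1CC[C@H](C)CC(OC)OC
F3 | step 13 | (4S,10R,13S)-8β-hydroxy-15,15-dimethoxy-17-norlabd-5-en-19-oic acid | O[C@H]1CC=C2[C@](C)(CCC[C@]2(C)C(=O)O)[C@H]1CC[C@H](C)CC(OC)OC
F4 | step 13 | (4S,5S,10S,13S)-8β-hydroxy-15,15-dimethoxy-17-norlabdan-19-oic acid (5β-H, cis-fused) | COC(OC)C[C@@H](C)CC[C@H]1[C@@H](O)CC[C@H]2[C@]1(C)CCC[C@]2(C)C(=O)O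
F5 | step 13 | (4S,5S,10S,13S)-15,15-dimethoxy-8-oxo-17-norlabdan-19-oic acid (5β-H, cis-fused) | COC(OC)C[C@@H](C)CC[C@H]1C(=O)CC[C@H]2[C@]1(C)CCC[C@]2(C)C(=O)O
F6 | step 8 | methyl (7aS)-1-[(1E,4S)-6,6-dimethoxy-4-methylhex-1-enyl]-1-hydroxy-7a-methyl-2,3,5,6,7,7a-hexahydro-1H-indene-4-carboxylate | OC1(/C=C/C[C@H](C)CC(OC)OC)CCC2=C(C(=O)OC)CCC[C@]12C
F7 | step 8 | methyl (10R)-11-bromo-15,15-dimethoxy-8-oxo-17,18-dinorlabd-4-en-19-oate (C9/C11 epimers, C13 as in 16) | O=C1CCC2=C(C(=O)OC)CCC[C@]2(C)C1C(Br)C[C@H](C)CC(OC)OC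
F8 | step 15 | (4S,5R,9S,10R,13S)-14-bromo-15-oxolabd-8(17)-en-19-oic acid (C14 epimers) | C=C1CC[C@@H]2[C@](C)(CCC[C@]2(C)C(=O)O)[C@H]1CC[C@H](C)C(Br)C=O
F9 | step 15 | (4S,5R,9S,10R,13S)-15-oxo-14-(triphenyl-λ5-phosphanylidene)labd-8(17)-en-19-oic acid | C=C1CC[C@@H]2[C@](C)(CCC[C@]2(C)C(=O)O)[C@H]1CC[C@H](C)C(C=O)=P(c3ccccc3)(c3ccccc3)c3ccccc3
F10 | step 15 | (4S,5S,9S,10R,13S)-15-oxolabd-8(17)-en-19-oic acid (5β-H, cis-fused) | O=CC[C@@H](C)CC[C@H]1C(=C)CC[C@H]2[C@]1(C)CCC[C@]2(C)C(=O)O
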